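**Retrosynthetic overview**
1. The last C–C bond is C6–C8'. It is made by B-alkyl Suzuki–Miyaura coupling of a ring B enol triflate with the hydroborated 6'-vinyl-1,2-dioxane. C1' is raised to the acid at the very end.
2. Enabling feature: ring-fusion carbon C8a is allylic to C1=C2 (ring A) and, through C8, homoallylic to C6=C7 (ring B). Moving each alkene by one position (C2=C3 with SiMe3 on C1; C7=C8 conjugated to a C6 ketone) makes C1–C8a the central σ-bond of the 1,5-diene C3=C2–C1–C8a–C8=C7. The cis H-4a/H-8a fusion is what a boat Cope shift delivers.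
3. The retro-Cope step trades C1–C8a for C3–C7 and gives a 7-endo-alkenylbicyclo[2.2.2]oct-5-en-2-one that already contains ring B. This cage comes from the silyl dienol ether of ketoisophorone and methyl vinyl ketone by an enantioselective Diels–Alder reaction.
4. Dioxane fragment: geranyl acetate, Evans syn aldol (C2', C3'), asymmetric epoxidation, perhydrolysis with inversion at C6', then peroxide SN2 closure with inversion at C3'.
5. Ring order: 1,2-dioxane (step 9); ring B (bought with ketoisophorone, caged in step 13); ring A last (step 17).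

Key step: step 17

Locants: the carbocycle is C1=C2(CH3)–C3–C4–C4a–C8a (ring A) and C4a–C5(CH3)2–C6=C7(CH3)–C8–C8a (ring B). The side chain runs C1' (carboxyl), C2' (CH3), C3' (dioxane CH–O), C4', C5', C6' (dioxane C–CH3), C7', C8' (bonded to C6).

Assumption: the sense of induction in step 13 is assigned by analogy with acyclic enone dienophiles bound to this class of catalyst. Should the antipode of 19 form, the (S)-catalyst is used.

**Step 1**
Reactants: 1 geranyl acetate
Product: 3 (2E)-3-methyl-6-oxohex-2-en-1-yl acetate, via secondary ozonide 2 (not isolated)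
Conditions: O3 (1.0 equiv), CH2Cl2, −78 °C; Me2S, −78 °C to rt
Reagents that add atoms: ozone [O-][O+]=O
Why: Ozonolysis with one equivalent of ozone should cleave the electron-rich C6=C7 alkene and spare the alkene that the allylic acetate deactivates; no stereocentre is formed.

**Step 2**
Reactants: 3 (2E)-3-methyl-6-oxohex-2-en-1-yl acetate; 4 (4R)-4-benzyl-3-propanoyl-1,3-oxazolidin-2-one
Product: 6 syn-aldol imide (2'R,3'S), via Z-boron enolate 5 (not isolated)
Conditions: 4, nBu2BOTf, Et3N, CH2Cl2, −78 to 0 °C; 3, −78 to 0 °C; pH 7 buffer, MeOH, H2O2, 0 °C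
Reagents that add atoms: none
Why: In this Evans syn aldol reaction the Z-boron enolate reacts through a chair Zimmerman–Traxler transition state on the face opposite the benzyl group, which sets C2' (R) and the carbinol C3' (S, to be inverted in step 9).

**Step 3**
Reactants: 6 syn-aldol imide
Product: 7 (2E,6S,7S)-6,8-dihydroxy-3,7-dimethyloct-2-en-1-yl acetate
Conditions: NaBH4, THF/H2O, 0 °C
Reagents that add atoms: none
Why: Reductive removal of the auxiliary works because borohydride attacks the activated imide carbonyl faster than the acetate, and the transient aldehyde is reduced before C2' can epimerise.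

**Step 4**
Reactants: 7 diol acetate
Product: 8 (2E,6S,7S)-8-[(tert-butyldiphenylsilyl)oxy]-6-hydroxy-3,7-dimethyloct-2-en-1-yl acetate
Conditions: TBDPSCl, imidazole, CH2Cl2, 0 °C
Reagents that add atoms: tert-butyldiphenylsilyl chloride CC(C)(C)[Si](Cl)(c1ccccc1)c1ccccc1
Why: Selective silylation should succeed because the bulky chlorosilane reacts only with the primary C1' hydroxyl.

**Step 5**
Reactants: 8 silyl ether
Product: 9 (2E,6S,7S)-8-[(tert-butyldiphenylsilyl)oxy]-3,7-dimethyl-6-[(methylsulfonyl)oxy]oct-2-en-1-yl acetate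
Conditions: MsCl, Et3N, CH2Cl2, 0 °C
Reagents that add atoms: methanesulfonyl chloride CS(=O)(=O)Cl
Why: O-sulfonylation turns C3'–OH into a leaving group with retention, and with C1' at the alcohol level no E1cB elimination is open.

**Step 6**
Reactants: 9 mesylate acetate
Product: 10 (2S,3S,6E)-1-[(tert-butyldiphenylsilyl)oxy]-8-hydroxy-2,6-dimethyloct-6-en-3-yl methanesulfonate
Conditions: K2CO3 (cat.), MeOH, 0 °C
Reagents that add atoms: none
Why: Base-catalysed transesterification frees the allylic alcohol, while the hindered secondary mesylate and the silyl ether are inert to carbonate in cold methanol.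

**Step 7**
Reactants: 10 allylic alcohol
Product: 11 (2S,3S)-1-[(tert-butyldiphenylsilyl)oxy]-5-[(2R,3R)-3-(hydroxymethyl)-2-methyloxiran-2-yl]-2-methylpentan-3-yl methanesulfonate
Conditions: Ti(OiPr)4 (10 mol %), D-(−)-diethyl tartrate (12 mol %), tBuOOH, 4 Å molecular sieves, CH2Cl2, −20 °C
Reagents that add atoms: tert-butyl hydroperoxide CC(C)(C)OO
Why: In the Katsuki–Sharpless asymmetric epoxidation the D-(−)-tartrate titanium complex delivers oxygen to the alkene face that gives the (2R,3R)-epoxide under reagent control, since the existing centres are remote.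

**Step 8**
Reactants: 11 epoxy alcohol
Product: 12 (2S,3S,6S,7R)-1-[(tert-butyldiphenylsilyl)oxy]-6-hydroperoxy-7,8-dihydroxy-2,6-dimethyloctan-3-yl methanesulfonate
Conditions: anhydrous H2O2 in Et2O, H3PMo12O40 (5 mol %), rt
Reagents that add atoms: hydrogen peroxide OO
Why: In this acid-catalysed perhydrolysis of an epoxide, H2O2 opens the activated oxirane from the rear at the tertiary carbon, the one remote from the inductively deactivating CH2OH, so C6' is set by inversion.

**Step 9**
Reactants: 12 hydroperoxy mesylate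
Product: 13 (1R)-1-[(3S,6R)-6-{(2S)-1-[(tert-butyldiphenylsilyl)oxy]propan-2-yl}-3-methyl-1,2-dioxan-3-yl]ethane-1,2-diol
Conditions: KOtBu (1.0 equiv), 18-crown-6, THF, 0 °C
Reagents that add atoms: none
Why: In this intramolecular SN2 alkylation of a hydroperoxide (6-exo-tet), one equivalent of base deprotonates only the much more acidic OOH, and the peroxide anion displaces the mesylate with inversion, closing the 1,2-dioxane and setting C3' (R).

**Step 10**
Reactants: 13 dioxane diol
Product: 14 (3S,6R)-6-{(2S)-1-[(tert-butyldiphenylsilyl)oxy]propan-2-yl}-3-methyl-1,2-dioxane-3-carbaldehyde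
Conditions: NaIO4, THF/pH 7 buffer, 0 °C
Reagents that add atoms: none
Why: Malaprade glycol cleavage removes the extra CH2OH carbon under neutral oxidising conditions that leave the O–O bond alone, and the aldehyde cannot enolise because C6' is quaternary.

**Step 11**
Reactants: 14 peroxy aldehyde
Product: 15 tert-butyl({(2S)-2-[(3R,6S)-6-ethenyl-6-methyl-1,2-dioxan-3-yl]propyl}oxy)diphenylsilane
Conditions: Ph3PCH3Br, KN(SiMe3)2, THF, 0 °C; 14, −78 to 0 °C
Reagents that add atoms: methyltriphenylphosphonium bromide C[P+](c1ccccc1)(c1ccccc1)c1ccccc1.[Br-]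
Why: Wittig methylenation installs C8', and the salt-derived ylide, used without excess base or free phosphine, should add to the aldehyde far faster than it attacks the dialkyl peroxide.

**Step 12**
Reactants: 16 ketoisophorone
Product: 17 4-[(tert-butyldimethylsilyl)oxy]-2,6,6-trimethylcyclohexa-2,4-dien-1-one
Conditions: TBSOTf, Et3N, CH2Cl2, 0 °C
Reagents that add atoms: tert-butyldimethylsilyl trifluoromethanesulfonate CC(C)(C)[Si](C)(C)OS(=O)(=O)C(F)(F)F
Why: Soft enolisation and O-silylation take the unhindered C8a ketone, which enolises toward C4a to give the fully conjugated dienone, while the C6 ketone has no α-hydrogen.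

**Step 13**
Reactants: 17 silyloxy dienone; 18 methyl vinyl ketone
Product: 19 (1S,4R,7S)-7-endo-acetyl-5-[(tert-butyldimethylsilyl)oxy]-1,3,3-trimethylbicyclo[2.2.2]oct-5-en-2-one
Conditions: (R)-1-(2-methylphenyl)-3,3-diphenyltetrahydro-1H,3H-pyrrolo[1,2-c][1,3,2]oxazaborole (20 mol %), HN(SO2CF3)2 (18 mol %), CH2Cl2, −78 to −40 °C
Reagents that add atoms: none
Why: In this catalytic enantioselective Diels–Alder reaction of a 2-silyloxy diene, the C8a silyloxy group makes C4a the nucleophilic terminus (bonds C4–C4a and C3–C7, "para" product), the endo rule places the acetyl group syn to the new C8=C8a bridge, and the shielded face of the catalyst-bound enone fixes the absolute configuration of C4a, C7 and C3.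

**Step 14**
Reactants: 19 acetyl cage ketone
Product: 20 (1R,4R,7S)-5-[(tert-butyldimethylsilyl)oxy]-1,3,3-trimethyl-7-endo-[(1E)-1-(trimethylsilyl)prop-1-en-2-yl]bicyclo[2.2.2]oct-5-en-2-one
Conditions: Cp2Ti(CH2SiMe3)2, toluene, 100 °C, dark
Reagents that add atoms: bis(cyclopentadienyl)bis(trimethylsilylmethyl)titanium C[Si](C)(C)C[Ti](C[Si](C)(C)C)(C1C=CC=C1)C1C=CC=C1
Why: In this Petasis-type carbonyl olefination the non-basic titanium alkylidene converts only the methyl ketone, because C6=O lies between two quaternary carbons, without epimerising C3, and SiMe3 should settle cis to the smaller CH3 (E); the Z isomer would converge in step 18.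

**Step 15**
Reactants: 20 vinylsilane silyl enol ether
Product: 22 (1R,4R,7S)-enol triflate of the C8a ketone, via cesium enolate 21 (not isolated)
Conditions: CsF, PhN(SO2CF3)2, DME, rt
Reagents that add atoms: N-phenylbis(trifluoromethanesulfonimide) FC(F)(F)S(=O)(=O)N(c1ccccc1)S(=O)(=O)C(F)(F)F
Why: Fluoride-triggered release of the regiodefined enolate and O-triflation should be clean because the other α-carbon is a bridgehead and, with the acetyl group gone, no retro-Michael path remains.

**Step 16**
Reactants: 22 enol triflate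
Product: 23 (1S,4S,7S)-1,3,3-trimethyl-7-endo-[(1E)-1-(trimethylsilyl)prop-1-en-2-yl]bicyclo[2.2.2]oct-5-en-2-one
Conditions: Pd(OAc)2 (5 mol %), PPh3, HCO2H, nBu3N, DMF, 60 °C
Reagents that add atoms: none
Why: Palladium-catalysed formate hydrogenolysis of an enol triflate replaces the activating oxygen on C8a by hydrogen and leaves the ketone and the vinylsilane untouched.

**Step 17**
Reactants: 23 7-endo-alkenyl cage ketone
Product: 24 (1S,4aS,8aS)-2,5,5,7-tetramethyl-1-(trimethylsilyl)-4,4a,5,8a-tetrahydronaphthalen-6(1H)-one (route locants, cis-fused)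
Conditions: mesitylene, BHT, base-washed sealed tube, 190 °C
Reagents that add atoms: none
Why: This is a thermal Cope rearrangement in which the six-electron [3,3] shift breaks C3–C7 of the bridged skeleton and forms C1–C8a through the boat transition state that the bicyclo[2.2.2]octene imposes on its 7-endo alkenyl group; the closest known reaction type is the Cope rearrangement of 7-endo-vinylbicyclo[2.2.2]oct-5-en-2-ones to cis-fused octalenones. Ring A (C1, C2, C3, C4, C4a, C8a) closes by sigmatropic C1–C8a bond formation while ring B is released intact from the cage. C8a is set by suprafacial bonding on the only face of C8=C8a that the endo group can reach, the face syn to the C3–C4 bridge, so H-8a ends cis to H-4a, whose configuration is untouched; the temporary C1 centre follows from the E-vinylsilane geometry in the boat array. The step needs the [3,3] shift to outrun cycloreversion to an achiral diene and dienone, which would erode enantiopurity; relief of cage strain, the new conjugation C6(=O)–C7=C8 and the enforced proximity of C1 and C8a secure this. The product carries SiMe3 on C1 next to C2=C3 and an enone in ring B, the two handles from which both ring alkenes of the target are placed regiospecifically.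

**Step 18**
Reactants: 24 allylsilane enone
Product: 25 (4aS,8aS)-2,5,5,7-tetramethyl-4,4a,5,8a-tetrahydronaphthalen-6(3H)-one (route locants)
Conditions: CF3CO2H, CH2Cl2, 0 °C; aq. NaHCO3
Reagents that add atoms: none
Why: In the protodesilylation of an allylsilane (SE2') the proton adds to C3, the tertiary β-silyl cation at C2 loses silicon, and the alkene lands regiospecifically at C1=C2; the electron-poor enone is not protonated.

**Step 19**
Reactants: 25 dienone
Product: 27 (4aS,8aR)-2,5,5,7-tetramethyl-3,4,4a,5,8,8a-hexahydronaphthalen-6-yl trifluoromethanesulfonate (route locants), via lithium enolate 26 (not isolated)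
Conditions: LiBH(sBu)3, THF, −78 °C; N-(5-chloro-2-pyridyl)bis(trifluoromethanesulfonimide), −78 to 0 °C
Reagents that add atoms: N-(5-chloro-2-pyridyl)bis(trifluoromethanesulfonimide) FC(F)(F)S(=O)(=O)N(c1ccc(Cl)cn1)S(=O)(=O)C(F)(F)F
Why: In this conjugate reduction with enolate trapping, the bulky hydride adds 1,4 at C8 because C6=O is blocked by C5(CH3)2 and C7–CH3, and O-triflation of the resulting C6=C7 enolate fixes the tetrasubstituted alkene.

**Step 20**
Reactants: 15 vinyl dioxane; 27 enol triflate
Product: 29 coupled silyl ether (complete carbon skeleton), via B-alkyl-9-BBN 28 (not isolated)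
Conditions: 15, 9-BBN-H, THF, 0 °C to rt; H2O; 27, PdCl2(dppf) (10 mol %), AsPh3, Cs2CO3, DMF, rt to 40 °C
Reagents that add atoms: none
Why: Hydroboration followed by B-alkyl Suzuki–Miyaura coupling puts boron on terminal C8', three bonds from the peroxide oxygen so that no β-elimination is open, and saturated dialkyl peroxides are known to survive couplings run with zerovalent palladium under mild carbonate conditions.

**Step 21**
Reactants: 29 coupled silyl ether
Product: 30 primary alcohol (C1'–OH)
Conditions: HF·pyridine, pyridine, THF, 0 °C to rt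
Reagents that add atoms: none
Why: Buffered fluoride desilylation avoids the basic conditions that would trigger Kornblum–DeLaMare cleavage at C3'–H and is too weakly acidic to move the alkenes.

**Step 22**
Reactants: 30 primary alcohol
Product: 32 target acid CNP0122760.1, via aldehyde 31 (not isolated)
Conditions: TEMPO (20 mol %), PhI(OAc)2, MeCN/pH 7 buffer, 0 °C to rt
Reagents that add atoms: water O
Why: Oxoammonium (TEMPO) oxidation takes the alcohol through the aldehyde hydrate to the acid under near-neutral conditions, which should spare both alkenes and the O–O bond and keep C2' from epimerising or undergoing β-elimination.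

**Compound list**
1 | geranyl acetate | CC(C)=CCC/C(C)=C/COC(C)=O | starting material
2 | secondary ozonide of the C6=C7 alkene of 1 | CC(=O)OC/C=C(\C)CCC1OOC(C)(C)O1 | intermediate
3 | (2E)-3-methyl-6-oxohex-2-en-1-yl acetate | CC(=O)OC/C=C(\C)CCC=O | intermediate
4 | (4R)-4-benzyl-3-propanoyl-1,3-oxazolidin-2-one | CCC(=O)N1[C@H](Cc2ccccc2)COC1=O | starting material
5 | Z-dibutylboron enolate of 4 | C/C=C(\OB(CCCC)CCCC)N1[C@H](Cc2ccccc2)COC1=O | intermediate
6 | (2E,6S,7R)-8-[(4R)-4-benzyl-2-oxo-1,3-oxazolidin-3-yl]-6-hydroxy-3,7-dimethyl-8-oxooct-2-en-1-yl acetate | CC(=O)OC/C=C(\C)CC[C@H](O)[C@@H](C)C(=O)N1[C@H](Cc2ccccc2)COC1=O | intermediate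
7 | (2E,6S,7S)-6,8-dihydroxy-3,7-dimethyloct-2-en-1-yl acetate | CC(=O)OC/C=C(\C)CC[C@H](O)[C@@H](C)CO | intermediate
8 | (2E,6S,7S)-8-[(tert-butyldiphenylsilyl)oxy]-6-hydroxy-3,7-dimethyloct-2-en-1-yl acetate | CC(=O)OC/C=C(\C)CC[C@H](O)[C@@H](C)CO[Si](c1ccccc1)(c1ccccc1)C(C)(C)C | intermediate
9 | (2E,6S,7S)-8-[(tert-butyldiphenylsilyl)oxy]-3,7-dimethyl-6-[(methylsulfonyl)oxy]oct-2-en-1-yl acetate | CC(=O)OC/C=C(\C)CC[C@H](OS(C)(=O)=O)[C@@H](C)CO[Si](c1ccccc1)(c1ccccc1)C(C)(C)C | intermediate
10 | (2S,3S,6E)-1-[(tert-butyldiphenylsilyl)oxy]-8-hydroxy-2,6-dimethyloct-6-en-3-yl methanesulfonate | OC/C=C(\C)CC[C@H](OS(C)(=O)=O)[C@@H](C)CO[Si](c1ccccc1)(c1ccccc1)C(C)(C)C | intermediate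
11 | (2S,3S)-1-[(tert-butyldiphenylsilyl)oxy]-5-[(2R,3R)-3-(hydroxymethyl)-2-methyloxiran-2-yl]-2-methylpentan-3-yl methanesulfonate | OC[C@H]1O[C@]1(C)CC[C@H](OS(C)(=O)=O)[C@@H](C)CO[Si](c2ccccc2)(c2ccccc2)C(C)(C)C | intermediate
12 | (2S,3S,6S,7R)-1-[(tert-butyldiphenylsilyl)oxy]-6-hydroperoxy-7,8-dihydroxy-2,6-dimethyloctan-3-yl methanesulfonate | OC[C@@H](O)[C@](OO)(C)CC[C@H](OS(C)(=O)=O)[C@@H](C)CO[Si](c1ccccc1)(c1ccccc1)C(C)(C)C | intermediate
13 | (1R)-1-[(3S,6R)-6-{(2S)-1-[(tert-butyldiphenylsilyl)oxy]propan-2-yl}-3-methyl-1,2-dioxan-3-yl]ethane-1,2-diol | OC[C@@H](O)[C@]1(C)CC[C@H]([C@@H](C)CO[Si](c2ccccc2)(c2ccccc2)C(C)(C)C)OO1 | intermediate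
14 | (3S,6R)-6-{(2S)-1-[(tert-butyldiphenylsilyl)oxy]propan-2-yl}-3-methyl-1,2-dioxane-3-carbaldehyde | O=C[C@]1(C)CC[C@H]([C@@H](C)CO[Si](c2ccccc2)(c2ccccc2)C(C)(C)C)OO1 | intermediate
15 | tert-butyl({(2S)-2-[(3R,6S)-6-ethenyl-6-methyl-1,2-dioxan-3-yl]propyl}oxy)diphenylsilane | C=C[C@]1(C)CC[C@H]([C@@H](C)CO[Si](c2ccccc2)(c2ccccc2)C(C)(C)C)OO1 | intermediate
16 | ketoisophorone (2,6,6-trimethylcyclohex-2-ene-1,4-dione) | CC1=CC(=O)CC(C)(C)C1=O | starting material
17 | 4-[(tert-butyldimethylsilyl)oxy]-2,6,6-trimethylcyclohexa-2,4-dien-1-one | CC1=CC(O[Si](C)(C)C(C)(C)C)=CC(C)(C)C1=O | intermediate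
18 | methyl vinyl ketone (but-3-en-2-one) | CC(=O)C=C | starting material
19 | (1S,4R,7S)-7-endo-acetyl-5-[(tert-butyldimethylsilyl)oxy]-1,3,3-trimethylbicyclo[2.2.2]oct-5-en-2-one | CC(=O)[C@H]1C[C@H]2C(O[Si](C)(C)C(C)(C)C)=C[C@]1(C)C(=O)C2(C)C | intermediate
20 | (1R,4R,7S)-5-[(tert-butyldimethylsilyl)oxy]-1,3,3-trimethyl-7-endo-[(1E)-1-(trimethylsilyl)prop-1-en-2-yl]bicyclo[2.2.2]oct-5-en-2-one | C[Si](C)(C)/C=C(\C)[C@H]1C[C@H]2C(O[Si](C)(C)C(C)(C)C)=C[C@]1(C)C(=O)C2(C)C | intermediate
21 | cesium enolate from 20 | C[Si](C)(C)/C=C(\C)[C@H]1C[C@H]2C([O-])=C[C@]1(C)C(=O)C2(C)C.[Cs+] | intermediate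
22 | (1R,4R,7S)-4,8,8-trimethyl-7-oxo-5-endo-alkenyl cage enol triflate (5-triflyloxy analogue of 20) | C[Si](C)(C)/C=C(\C)[C@H]1C[C@H]2C(OS(=O)(=O)C(F)(F)F)=C[C@]1(C)C(=O)C2(C)C | intermediate
23 | (1S,4S,7S)-1,3,3-trimethyl-7-endo-[(1E)-1-(trimethylsilyl)prop-1-en-2-yl]bicyclo[2.2.2]oct-5-en-2-one | C[Si](C)(C)/C=C(\C)[C@H]1C[C@H]2C=C[C@]1(C)C(=O)C2(C)C | intermediate
24 | (1S,4aS,8aS)-2,5,5,7-tetramethyl-1-(trimethylsilyl)-4,4a,5,8a-tetrahydronaphthalen-6(1H)-one (route locants) | C[Si](C)(C)[C@@H]1C(C)=CC[C@H]2[C@@H]1C=C(C)C(=O)C2(C)C | intermediate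
25 | (4aS,8aS)-2,5,5,7-tetramethyl-4,4a,5,8a-tetrahydronaphthalen-6(3H)-one (route locants) | CC1=C[C@H]2C=C(C)C(=O)C(C)(C)[C@H]2CC1 | intermediate
26 | lithium C6=C7 enolate from 25 | CC1=C[C@H]2CC(C)=C([O-])C(C)(C)[C@H]2CC1.[Li+] | intermediate
27 | (4aS,8aR)-2,5,5,7-tetramethyl-3,4,4a,5,8,8a-hexahydronaphthalen-6-yl trifluoromethanesulfonate (route locants) | CC1=C[C@H]2CC(C)=C(OS(=O)(=O)C(F)(F)F)C(C)(C)[C@H]2CC1 | intermediate
28 | B-(C8')-alkyl-9-borabicyclo[3.3.1]nonane from 15 | C(C[C@]1(C)CC[C@H]([C@@H](C)CO[Si](c2ccccc2)(c2ccccc2)C(C)(C)C)OO1)B1C2CCCC1CCC2 | intermediate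
29 | C1'-O-TBDPS ether of the C1' alcohol of the target skeleton (4aS,8aR,2'S,3'R,6'R) | CC1=C[C@H]2CC(C)=C(CC[C@]3(C)CC[C@H]([C@@H](C)CO[Si](c4ccccc4)(c4ccccc4)C(C)(C)C)OO3)C(C)(C)[C@H]2CC1 | intermediate
30 | C1' primary alcohol | CC1=C[C@H]2CC(C)=C(CC[C@]3(C)CC[C@H]([C@@H](C)CO)OO3)C(C)(C)[C@H]2CC1 | intermediate
31 | C1' aldehyde | CC1=C[C@H]2CC(C)=C(CC[C@]3(C)CC[C@H]([C@@H](C)C=O)OO3)C(C)(C)[C@H]2CC1 | intermediate
32 | CNP0122760.1 (4aS,8aR,2'R,3'R,6'R) | CC1=C[C@H]2CC(C)=C(CC[C@]3(C)CC[C@H]([C@@H](C)C(=O)O)OO3)C(C)(C)[C@H]2CC1 | target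

Total step count: 22. Longest linear sequence: 14 steps (steps 1–11, then 20–22).

**Steps most likely to fail**

Step 13. The hindered push–pull diene may react sluggishly. It may undergo acid-induced dienone–phenol rearrangement, or it may react by a stepwise double Michael path with poor facial selectivity. The fallback replaces catalyst control by auxiliary control and sets out from 17. An Et2AlCl-promoted Diels–Alder reaction with (4R)-3-acryloyl-4-benzyl-1,3-oxazolidin-2-one, whose chelated s-cis form is open only on the face opposite the benzyl group, should give the endo imide adduct F1. Transamidation with Me3Al and MeONHMe·HCl should give the Weinreb amide F2. MeMgBr then delivers the methyl ketone, and the route is rejoined at 19.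

Step 20. Oxidative addition and transmetalation at the triflate flanked by C5(CH3)2 and C7–CH3 may be too slow, so that protodeboronation, β-hydride elimination or slow reduction of the peroxide takes over. The fallback moves the union to C7'=C8' and sets out from 27 and 14. Palladium-catalysed methoxycarbonylation of 27 (Pd(OAc)2, dppp, CO, MeOH, Et3N) should give the methyl ester F3. DIBAL-H gives the allylic alcohol F4, and PPh3·HBr gives the phosphonium bromide F5. Its ylide (NaN(SiMe3)2, −78 °C) should undergo a Wittig reaction with aldehyde 14 to give the conjugated diene F6. Diimide (2-nitrobenzenesulfonohydrazide, Et3N) should then saturate only the disubstituted C7'=C8' alkene, and the route is rejoined at 29.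

Step 9. E2 elimination of the β-branched secondary mesylate, or ether formation by the C7' hydroxyl, may compete with the peroxide SN2 closure. The fallback reverses the order of the two C–O bond formations and sets out from 10. Displacement of the mesylate with 2-methoxyprop-2-yl hydroperoxide and CsOH in DMF (inversion at C3') should give the peroxyketal F7. Asymmetric epoxidation as in step 7 should give the epoxy peroxyketal F8. Aqueous acetic acid unmasks the secondary hydroperoxide F9, which under a trace of camphorsulfonic acid should open the epoxide 6-exo at the tertiary carbon with inversion. The route is rejoined at 13.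

**Further compounds**
F1 | step 13 | endo imide adduct of 17 and (4R)-3-acryloyl-4-benzyl-1,3-oxazolidin-2-one | O=C(N1[C@H](Cc2ccccc2)COC1=O)[C@H]1C[C@H]2C(O[Si](C)(C)C(C)(C)C)=C[C@]1(C)C(=O)C2(C)C
F2 | step 13 | Weinreb amide of the cage acid | CON(C)C(=O)[C@H]1C[C@H]2C(O[Si](C)(C)C(C)(C)C)=C[C@]1(C)C(=O)C2(C)C
F3 | step 20 | methyl (4aS,8aR)-2,5,5,7-tetramethyl-3,4,4a,5,8,8a-hexahydronaphthalene-6-carboxylate (route locants) | CC1=C[C@H]2CC(C)=C(C(=O)OC)C(C)(C)[C@H]2CC1
F4 | step 20 | C6-hydroxymethyl decalin diene | CC1=C[C@H]2CC(C)=C(CO)C(C)(C)[C@H]2CC1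
F5 | step 20 | C6-methylenetriphenylphosphonium bromide | CC1=C[C@H]2CC(C)=C(C[P+](c3ccccc3)(c3ccccc3)c3ccccc3)C(C)(C)[C@H]2CC1.[Br-]
F6 | step 20 | C7'=C8' diene from F5 and 14 | CC1=C[C@H]2CC(C)=C(/C=C/[C@]3(C)CC[C@H]([C@@H](C)CO[Si](c4ccccc4)(c4ccccc4)C(C)(C)C)OO3)C(C)(C)[C@H]2CC1
F7 | step 9 | C3' (2-methoxyprop-2-yl)peroxy allylic alcohol | OC/C=C(\C)CC[C@@H](OOC(C)(C)OC)[C@@H](C)CO[Si](c1ccccc1)(c1ccccc1)C(C)(C)C
F8 | step 9 | (2R,3R)-epoxy alcohol peroxyketal | OC[C@H]1O[C@]1(C)CC[C@@H](OOC(C)(C)OC)[C@@H](C)CO[Si](c2ccccc2)(c2ccccc2)C(C)(C)C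
F9 | step 9 | C3' hydroperoxy epoxy alcohol | OC[C@H]1O[C@]1(C)CC[C@@H](OO)[C@@H](C)CO[Si](c2ccccc2)(c2ccccc2)C(C)(C)C
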